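The top flavan unit is all-cis (2R,3R,4S, a 4α→8 link), which cationic C4 coupling cannot give, so its ring C is built onto C8 of a B2-type dimer. The route rests on cutting O1–C2 of that unit. C2 is benzylic to ring B and, at the flav-3-ene level, allylic to C3=C4, so the ring A phenol can capture a 1,1,3-triaryl-2-alkoxyallyl cation. One chiral-acid dehydration forms O1–C2, closes ring C and sets C2, which then relays C4 and C3. The precursor is a tertiary allylic carbinol carrying the dimer, ring A with a single free ortho-phenol, and a MOM enol ether.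

Key step: step 13

Assumption: the phosphoramide enantiomer is taken to be the one that favours 2R in the chromene closure on the enantiopure dimer.

Ring D below means the aromatic ring of the middle unit that carries C8. "Dimer-8-yl" means the (4β→8) dimer of steps 5 and 11 bonded through C8 of its upper unit.

Step 1
Reactants: 1 (−)-epicatechin
Product: 2 5,7,3',4'-tetra-O-benzyl-(−)-epicatechin (2R,3R; 3-OH free)
Conditions: BnBr (4.4 equiv), K2CO3, DMF, 0 °C to rt, argon
Reagents that add atoms: benzyl bromide, BrCc1ccccc1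
Why: Williamson etherification in which carbonate deprotonates only the four phenols, so the secondary 3-OH stays free, and the mild oxygen-free medium leaves C2 and C3 untouched.

Step 2
Reactants: 2 5,7,3',4'-tetra-O-benzyl-(−)-epicatechin
Product: 3 5,7,3',4'-tetra-O-benzyl-3-O-(tert-butyldimethylsilyl)-(−)-epicatechin
Conditions: TBSCl, imidazole, DMF, rt
Reagents that add atoms: tert-butyldimethylsilyl chloride, CC(C)(C)[Si](C)(C)Cl
Why: Imidazole-promoted silylation of the only free hydroxyl installs a group that tolerates Lewis acid at −78 °C and aryllithium chemistry and is later removed by fluoride.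

Step 3
Reactants: 3 5,7,3',4'-tetra-O-benzyl-3-O-TBS-epicatechin
Product: 4 4β-(2-ethoxyethoxy)-5,7,3',4'-tetra-O-benzyl-3-O-TBS-epicatechin (2,3-cis-3,4-trans)
Conditions: DDQ, EtOCH2CH2OH, CH2Cl2, rt
Reagents that add atoms: 2-ethoxyethanol, CCOCCO
Why: DDQ benzylic oxidation abstracts hydride from C4 to give the ring A-stabilised cation, which the alcohol traps anti to the 3-silyloxy group (3,4-trans), and this centre serves only to carry the leaving group.

Step 4
Reactants: 4 4β-(2-ethoxyethoxy)-tetra-O-benzyl-3-O-TBS-epicatechin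
Product: 5 8-bromo-4β-(2-ethoxyethoxy)-5,7,3',4'-tetra-O-benzyl-3-O-TBS-epicatechin
Conditions: NBS (1.0 equiv), CH2Cl2, −78 to 0 °C
Reagents that add atoms: N-bromosuccinimide, O=C1CCC(=O)N1Br
Why: Electrophilic aromatic bromination of the phloroglucinol-type ring, known to go to C8 in benzylated flavan-3-ols; the bromine blocks self-condensation in step 5 and is the lithiation handle in step 11.

Step 5
Reactants: 5 8-bromo-4β-(2-ethoxyethoxy) electrophile; 3 tetra-O-benzyl-3-O-TBS-epicatechin (1.5 equiv)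
Product: 6 8-bromo (4β→8) dimer: C4 of the 8-bromo upper unit bonded to C8 of the lower unit, both units 5,7,3',4'-tetra-O-benzyl-3-O-TBS-epicatechin, upper unit 2,3-cis-3,4-trans
Conditions: TMSOTf (0.2 equiv), CH2Cl2, −78 °C; Et3N quench
Reagents that add atoms: none
Why: In this Lewis-acid-promoted Friedel–Crafts flavanyl coupling the C4 ether ionises and C8 of 3 attacks anti to the 3-OTBS group, setting the middle-unit C4 as 3,4-trans (4β), as is general for epicatechin-derived C4 cations.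

Step 6
Reactants: 7 2',4',6'-trihydroxyacetophenone
Product: 8 1-[2,4-bis(benzyloxy)-6-hydroxyphenyl]ethanone
Conditions: BnBr (2.1 equiv), K2CO3, DMF, rt
Reagents that add atoms: benzyl bromide, BrCc1ccccc1
Why: Williamson etherification in which the last ortho-phenol, locked in a hydrogen bond to the ketone, reacts slowest, so two equivalents stop at the dibenzyl ether.

Step 7
Reactants: 8 1-[2,4-bis(benzyloxy)-6-hydroxyphenyl]ethanone
Product: 9 1-[2-(allyloxy)-4,6-bis(benzyloxy)phenyl]ethanone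
Conditions: allyl bromide, K2CO3, DMF, 60 °C
Reagents that add atoms: allyl bromide, C=CCBr
Why: Williamson etherification tags the future O1 with a group that zerovalent palladium removes under basic conditions, so this oxygen never has to be distinguished from benzyl ethers flanking a carbonyl.

Step 8
Reactants: 9 1-[2-(allyloxy)-4,6-bis(benzyloxy)phenyl]ethanone
Product: 12 1-[2-(allyloxy)-4,6-bis(benzyloxy)phenyl]-2-hydroxyethanone, via trimethylsilyl enol ether 10 (not isolated), via alpha-silyloxy ketone 11 (not isolated)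
Conditions: i) TMSOTf, Et3N, CH2Cl2, 0 °C; ii) mCPBA (1.05 equiv), CH2Cl2, −20 °C; iii) citric acid (cat.), THF/H2O, rt
Reagents that add atoms: 3-chloroperoxybenzoic acid, OOC(=O)c1cccc(Cl)c1; trimethylsilyl triflate, C[Si](C)(C)OS(=O)(=O)C(F)(F)F (silyl group of 10 and 11 only)
Why: In this Rubottom oxidation the silyl enol ether is far more nucleophilic than the allyl group or the arene, so the peracid oxidises only that double bond, and silyl migration followed by mild hydrolysis gives the alpha-hydroxy ketone.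

Step 9
Reactants: 12 1-[2-(allyloxy)-4,6-bis(benzyloxy)phenyl]-2-hydroxyethanone
Product: 13 1-[2-(allyloxy)-4,6-bis(benzyloxy)phenyl]-2-(methoxymethoxy)ethanone
Conditions: MOMCl, i-Pr2NEt, CH2Cl2, 0 °C to rt
Reagents that add atoms: chloromethyl methyl ether, COCCl
Why: Alkylation of the primary alcohol to its MOM ether; a MOM group is preferred to a methyl group because it can later be taken off the enol oxygen without the aqueous acid that would re-ionise the allylic O1–C2 bond.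

Step 10
Reactants: 13 2-(methoxymethoxy) ketone; 14 3,4-bis(benzyloxy)benzaldehyde
Product: 15 (Z)-1-[2-(allyloxy)-4,6-bis(benzyloxy)phenyl]-3-[3,4-bis(benzyloxy)phenyl]-2-(methoxymethoxy)prop-2-en-1-one
Conditions: KOH, EtOH/THF, rt
Reagents that add atoms: none
Why: Claisen–Schmidt condensation (aldol addition, then E1cB loss of water), known for alpha-alkoxyacetophenones, delivers the complete C2–C3–C4 enol ether unit with ring B trans to the carbonyl and needs no alpha-metallated enol ether.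

Step 11
Reactants: 6 8-bromo (4β→8) dimer; 15 alpha-(methoxymethoxy)chalcone (1.3 equiv)
Product: 17 (Z)-1-[2-(allyloxy)-4,6-bis(benzyloxy)phenyl]-1-(dimer-8-yl)-3-[3,4-bis(benzyloxy)phenyl]-2-(methoxymethoxy)prop-2-en-1-ol (both carbinol epimers), via 8-lithio dimer 16 (not isolated)
Conditions: t-BuLi (2.0 equiv), THF, −78 °C; then 15, −78 to −40 °C; aq NH4Cl; Et3N-deactivated silica
Reagents that add atoms: tert-butyllithium, [Li]C(C)(C)C (lithium of 16 only)
Why: Bromine–lithium exchange is followed by 1,2-addition of the aryllithium to a non-enolisable enone whose alpha-alkoxy group polarises the alkene against conjugate addition; 2,6-dialkoxyaryllithiums are known to add to ortho-alkoxylated aryl ketones, and the new carbinol centre needs no control because it is erased in step 13.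

Step 12
Reactants: 17 O-allyl tertiary carbinol
Product: 18 (Z)-1-[2,4-bis(benzyloxy)-6-hydroxyphenyl]-1-(dimer-8-yl)-3-[3,4-bis(benzyloxy)phenyl]-2-(methoxymethoxy)prop-2-en-1-ol (both carbinol epimers; precursor of the key step)
Conditions: Pd(PPh3)4 (5 mol %), morpholine, THF, rt, dark; short basic alumina plug, used at once
Reagents that add atoms: none
Why: Tsuji–Trost deallylation: zerovalent palladium ionises only the aryl allyl ether and morpholine takes up the allyl group, so one phenol is freed in a basic medium in which the acid-labile carbinol cannot ionise.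

Step 13
Reactants: 18 tertiary allylic carbinol with one free ring A phenol
Product: 20 (2R)-5,7-bis(benzyloxy)-2-[3,4-bis(benzyloxy)phenyl]-3-(methoxymethoxy)-4-(dimer-8-yl)-2H-chromene (flav-3-ene; both 3-O-TBS groups of the dimer retained), via allyl cation 19 (not isolated)
Conditions: 3,3'-bis(2,4,6-triisopropylphenyl)-1,1'-binaphthyl-2,2'-diyl N-(trifluoromethylsulfonyl)phosphoramide (10 mol %; antipode chosen for the 2R configuration), 4 Å molecular sieves, toluene/CH2Cl2 4:1, −60 °C, dark; Et3N quench at −60 °C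
Reagents that add atoms: none
Why: The strong chiral acid protonates the tertiary hydroxyl and water leaves, giving allyl cation 19 (delocalised over C4, C3 and C2; its conjugate base is the vinylogous ortho-quinone methide) as a contact ion pair with the phosphoramide anion, which also hydrogen-bonds the ring A phenol. The closest known reaction is the N-triflyl-phosphoramide-catalysed intramolecular allylic substitution of ortho-(hydroxyallyl)phenols to 2-substituted 2H-chromenes. Ring C closes by 6-endo-trig attack of the phenol oxygen on the ring B terminus C2, equally describable as an oxa-6π electrocyclisation, and the released proton regenerates the catalyst. C2, the only new stereocentre, is set as R by the chiral counter-anion, because the stereocentres of the dimer lie beyond the orthogonal ring D and both carbinol epimers converge on the same planar cation. The step needs one oxygen nucleophile and one site of attack: only the oxygen carried as the allyl ether is free, attack at C4 would require a four-membered ring, and every ortho position of rings A and D is oxygenated, so Friedel–Crafts closure there is blocked. Low temperature, low acid loading and the cold amine quench keep the product, itself an ionisable allylic aryl ether, from re-opening.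

Step 14
Reactants: 20 (2R)-3-(methoxymethoxy)flav-3-ene bis-TBS ether
Product: 21 (2R)-3-(methoxymethoxy)flav-3-ene diol (3-OH of the middle and bottom units free)
Conditions: Bu4NF, THF, 0 °C to rt, dark
Reagents that add atoms: none
Why: Fluoride desilylation runs in a basic, acid-free medium, in which the MOM enol ether (which keeps the top C3 oxygen masked) and the allylic O1–C2 bond are inert.

Step 15
Reactants: 21 flav-3-ene diol; 22 3,4,5-tris(benzyloxy)benzoic acid (4 equiv)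
Product: 23 (2R)-3-(methoxymethoxy)flav-3-ene bis(3,4,5-tri-O-benzylgallate) (esters at O3 of the middle and bottom units)
Conditions: DCC, DMAP, CH2Cl2, rt, dark
Reagents that add atoms: none
Why: Steglich esterification, the established way to galloylate benzylated procyanidins, acylates the only two hydroxyl groups present, so the top C3 oxygen needs no separate protection step.

Step 16
Reactants: 23 3-(methoxymethoxy)flav-3-ene bis-gallate
Product: 25 (2R,4S)-flavan-3-one bis-gallate (top unit 2,4-cis: ring B and ring D on the same face), via trimethylsilyl enol ether 24 (not isolated)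
Conditions: TMSOTf (3 equiv), 2,2'-bipyridyl (4.5 equiv), CH2Cl2, 0 °C; then H2O, 0 °C; crude product taken on directly
Reagents that add atoms: trimethylsilyl triflate, C[Si](C)(C)OS(=O)(=O)C(F)(F)F (silyl group of 24 only)
Why: Proposed new method: the silyl triflate/2,2'-bipyridyl pair is known to turn aryl MOM ethers into aryl silyl ethers in a weakly basic medium that leaves even trityl ethers intact, and it is extended here to an enol MOM ether, whose oxygen is conjugated in the same way; the silylated bipyridinium activates the acetal, bipyridyl carries off the MeOCH2 fragment as a pyridinium salt and the enol oxygen ends up silylated (24), so no Brønsted acid able to ionise the allylic O1–C2 bond is present; water then cleaves the Si–O bond and the enol is protonated at C4 under kinetic control on the face opposite the pseudo-axial ring B, which places ring D cis to ring B (4S).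

Step 17
Reactants: 25 (2R,4S)-flavan-3-one bis-gallate
Product: 26 octadeca-O-benzyl trimer bis-gallate with all-cis (2R,3R,4S) top unit and free top 3-OH
Conditions: LiBH(s-Bu)3 (2 equiv), LiBr, THF, −78 °C; AcOH quench at −78 °C
Reagents that add atoms: none
Why: Ketone reduction with a bulky trialkylborohydride is the known way from benzylated flavan-3-ones to 2,3-cis flavan-3-ols; hydride can reach C3 only from the face opposite the cis-disposed aryl groups at C2 and C4, which puts the hydroxyl on their side (3R, all-cis), and at −78 °C the gallate esters are not attacked and reduction outruns enolisation.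

Step 18
Reactants: 26 octadeca-O-benzyl trimer bis-gallate
Product: 27 CNP0279403.2
Conditions: H2 (1 atm), Pd(OH)2/C, THF/MeOH/H2O, rt; filtration, lyophilisation
Reagents that add atoms: none
Why: Catalytic hydrogenolysis removes all eighteen benzyl ethers under neutral conditions known to spare the gallate esters, the interflavan bonds and the benzylic O1–C2 bonds of procyanidins, and it touches no stereocentre.

Compound list
1 | (−)-epicatechin | Oc1cc(O)c2c(c1)O[C@H](c1ccc(O)c(O)c1)[C@H](O)C2 | starting material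
2 | 5,7,3',4'-tetra-O-benzyl-(−)-epicatechin | c1c(OCc9ccccc9)cc(OCc9ccccc9)c2c1O[C@H](c1ccc(OCc9ccccc9)c(OCc9ccccc9)c1)[C@H](O)C2 | intermediate
3 | 5,7,3',4'-tetra-O-benzyl-3-O-TBS-(−)-epicatechin | c1c(OCc9ccccc9)cc(OCc9ccccc9)c2c1O[C@H](c1ccc(OCc9ccccc9)c(OCc9ccccc9)c1)[C@H](O[Si](C)(C)C(C)(C)C)C2 | intermediate
4 | 4β-(2-ethoxyethoxy) derivative of 3 | CC(C)(C)[Si](C)(C)O[C@@H]1[C@@H](OCCOCC)c2c(OCc9ccccc9)cc(OCc9ccccc9)cc2O[C@@H]1c1ccc(OCc9ccccc9)c(OCc9ccccc9)c1 | intermediate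
5 | 8-bromo derivative of 4 | CC(C)(C)[Si](C)(C)O[C@@H]1[C@@H](OCCOCC)c2c(OCc9ccccc9)cc(OCc9ccccc9)c(Br)c2O[C@@H]1c1ccc(OCc9ccccc9)c(OCc9ccccc9)c1 | intermediate
6 | 8-bromo (4β→8) dimer, octa-O-benzyl, bis-3-O-TBS | CC(C)(C)[Si](C)(C)O[C@@H]1[C@@H](c2c(OCc9ccccc9)cc(OCc9ccccc9)c3c2O[C@H](c2ccc(OCc9ccccc9)c(OCc9ccccc9)c2)[C@H](O[Si](C)(C)C(C)(C)C)C3)c2c(OCc9ccccc9)cc(OCc9ccccc9)c(Br)c2O[C@@H]1c1ccc(OCc9ccccc9)c(OCc9ccccc9)c1 | intermediate
7 | 2',4',6'-trihydroxyacetophenone | CC(=O)c1c(O)cc(O)cc1O | starting material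
8 | 1-[2,4-bis(benzyloxy)-6-hydroxyphenyl]ethanone | CC(=O)c1c(O)cc(OCc9ccccc9)cc1OCc9ccccc9 | intermediate
9 | 1-[2-(allyloxy)-4,6-bis(benzyloxy)phenyl]ethanone | CC(=O)c1c(OCC=C)cc(OCc9ccccc9)cc1OCc9ccccc9 | intermediate
10 | trimethylsilyl enol ether of 9 | C=C(O[Si](C)(C)C)c1c(OCC=C)cc(OCc9ccccc9)cc1OCc9ccccc9 | intermediate (not isolated)
11 | 2-(trimethylsilyloxy) ketone | C[Si](C)(C)OCC(=O)c1c(OCC=C)cc(OCc9ccccc9)cc1OCc9ccccc9 | intermediate (not isolated)
12 | 1-[2-(allyloxy)-4,6-bis(benzyloxy)phenyl]-2-hydroxyethanone | OCC(=O)c1c(OCC=C)cc(OCc9ccccc9)cc1OCc9ccccc9 | intermediate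
13 | 1-[2-(allyloxy)-4,6-bis(benzyloxy)phenyl]-2-(methoxymethoxy)ethanone | COCOCC(=O)c1c(OCC=C)cc(OCc9ccccc9)cc1OCc9ccccc9 | intermediate
14 | 3,4-bis(benzyloxy)benzaldehyde | O=Cc1ccc(OCc2ccccc2)c(OCc2ccccc2)c1 | starting material
15 | (Z)-alpha-(methoxymethoxy)chalcone | O=C(c1c(OCC=C)cc(OCc9ccccc9)cc1OCc9ccccc9)/C(OCOC)=C/c1ccc(OCc9ccccc9)c(OCc9ccccc9)c1 | intermediate
16 | 8-lithio (4β→8) dimer | CC(C)(C)[Si](C)(C)O[C@@H]1[C@@H](c2c(OCc9ccccc9)cc(OCc9ccccc9)c3c2O[C@H](c2ccc(OCc9ccccc9)c(OCc9ccccc9)c2)[C@H](O[Si](C)(C)C(C)(C)C)C3)c2c(OCc9ccccc9)cc(OCc9ccccc9)c([Li])c2O[C@@H]1c1ccc(OCc9ccccc9)c(OCc9ccccc9)c1 | intermediate (not isolated)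
17 | O-allyl tertiary allylic carbinol (carbinol epimers) | CC(C)(C)[Si](C)(C)O[C@@H]1[C@@H](c2c(OCc9ccccc9)cc(OCc9ccccc9)c3c2O[C@H](c2ccc(OCc9ccccc9)c(OCc9ccccc9)c2)[C@H](O[Si](C)(C)C(C)(C)C)C3)c2c(OCc9ccccc9)cc(OCc9ccccc9)c(C(O)(c3c(OCC=C)cc(OCc9ccccc9)cc3OCc9ccccc9)/C(OCOC)=C/c3ccc(OCc9ccccc9)c(OCc9ccccc9)c3)c2O[C@@H]1c1ccc(OCc9ccccc9)c(OCc9ccccc9)c1 | intermediate
18 | tertiary allylic carbinol with free ring A phenol (carbinol epimers), key-step precursor | CC(C)(C)[Si](C)(C)O[C@@H]1[C@@H](c2c(OCc9ccccc9)cc(OCc9ccccc9)c3c2O[C@H](c2ccc(OCc9ccccc9)c(OCc9ccccc9)c2)[C@H](O[Si](C)(C)C(C)(C)C)C3)c2c(OCc9ccccc9)cc(OCc9ccccc9)c(C(O)(c3c(O)cc(OCc9ccccc9)cc3OCc9ccccc9)/C(OCOC)=C/c3ccc(OCc9ccccc9)c(OCc9ccccc9)c3)c2O[C@@H]1c1ccc(OCc9ccccc9)c(OCc9ccccc9)c1 | intermediate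
19 | 1,1,3-triaryl-2-(methoxymethoxy)allyl cation (ion pair with the phosphoramide anion) | CC(C)(C)[Si](C)(C)O[C@@H]1[C@@H](c2c(OCc9ccccc9)cc(OCc9ccccc9)c3c2O[C@H](c2ccc(OCc9ccccc9)c(OCc9ccccc9)c2)[C@H](O[Si](C)(C)C(C)(C)C)C3)c2c(OCc9ccccc9)cc(OCc9ccccc9)c([C+](c3c(O)cc(OCc9ccccc9)cc3OCc9ccccc9)C(OCOC)=Cc3ccc(OCc9ccccc9)c(OCc9ccccc9)c3)c2O[C@@H]1c1ccc(OCc9ccccc9)c(OCc9ccccc9)c1 | intermediate (not isolated)
20 | (2R)-3-(methoxymethoxy)-4-(dimer-8-yl)flav-3-ene, bis-TBS, key-step product | CC(C)(C)[Si](C)(C)O[C@@H]1[C@@H](c2c(OCc9ccccc9)cc(OCc9ccccc9)c3c2O[C@H](c2ccc(OCc9ccccc9)c(OCc9ccccc9)c2)[C@H](O[Si](C)(C)C(C)(C)C)C3)c2c(OCc9ccccc9)cc(OCc9ccccc9)c(C3=C(OCOC)[C@@H](c4ccc(OCc9ccccc9)c(OCc9ccccc9)c4)Oc4cc(OCc9ccccc9)cc(OCc9ccccc9)c34)c2O[C@@H]1c1ccc(OCc9ccccc9)c(OCc9ccccc9)c1 | intermediate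
21 | (2R)-flav-3-ene diol | O[C@@H]1[C@@H](c2c(OCc9ccccc9)cc(OCc9ccccc9)c3c2O[C@H](c2ccc(OCc9ccccc9)c(OCc9ccccc9)c2)[C@H](O)C3)c2c(OCc9ccccc9)cc(OCc9ccccc9)c(C3=C(OCOC)[C@@H](c4ccc(OCc9ccccc9)c(OCc9ccccc9)c4)Oc4cc(OCc9ccccc9)cc(OCc9ccccc9)c34)c2O[C@@H]1c1ccc(OCc9ccccc9)c(OCc9ccccc9)c1 | intermediate
22 | 3,4,5-tris(benzyloxy)benzoic acid | OC(=O)c1cc(OCc2ccccc2)c(OCc2ccccc2)c(OCc2ccccc2)c1 | starting material
23 | (2R)-flav-3-ene bis(tri-O-benzylgallate) | O=C(O[C@@H]1[C@@H](c2c(OCc9ccccc9)cc(OCc9ccccc9)c3c2O[C@H](c2ccc(OCc9ccccc9)c(OCc9ccccc9)c2)[C@H](OC(=O)c2cc(OCc9ccccc9)c(OCc9ccccc9)c(OCc9ccccc9)c2)C3)c2c(OCc9ccccc9)cc(OCc9ccccc9)c(C3=C(OCOC)[C@@H](c4ccc(OCc9ccccc9)c(OCc9ccccc9)c4)Oc4cc(OCc9ccccc9)cc(OCc9ccccc9)c34)c2O[C@@H]1c1ccc(OCc9ccccc9)c(OCc9ccccc9)c1)c1cc(OCc9ccccc9)c(OCc9ccccc9)c(OCc9ccccc9)c1 | intermediate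
24 | (2R)-3-(trimethylsilyloxy)flav-3-ene bis-gallate | O=C(O[C@@H]1[C@@H](c2c(OCc9ccccc9)cc(OCc9ccccc9)c3c2O[C@H](c2ccc(OCc9ccccc9)c(OCc9ccccc9)c2)[C@H](OC(=O)c2cc(OCc9ccccc9)c(OCc9ccccc9)c(OCc9ccccc9)c2)C3)c2c(OCc9ccccc9)cc(OCc9ccccc9)c(C3=C(O[Si](C)(C)C)[C@@H](c4ccc(OCc9ccccc9)c(OCc9ccccc9)c4)Oc4cc(OCc9ccccc9)cc(OCc9ccccc9)c34)c2O[C@@H]1c1ccc(OCc9ccccc9)c(OCc9ccccc9)c1)c1cc(OCc9ccccc9)c(OCc9ccccc9)c(OCc9ccccc9)c1 | intermediate (not isolated)
25 | (2R,4S)-flavan-3-one bis-gallate (2,4-cis) | O=C(O[C@@H]1[C@@H](c2c(OCc9ccccc9)cc(OCc9ccccc9)c3c2O[C@H](c2ccc(OCc9ccccc9)c(OCc9ccccc9)c2)[C@H](OC(=O)c2cc(OCc9ccccc9)c(OCc9ccccc9)c(OCc9ccccc9)c2)C3)c2c(OCc9ccccc9)cc(OCc9ccccc9)c([C@@H]3c4c(OCc9ccccc9)cc(OCc9ccccc9)cc4O[C@H](c4ccc(OCc9ccccc9)c(OCc9ccccc9)c4)C3=O)c2O[C@@H]1c1ccc(OCc9ccccc9)c(OCc9ccccc9)c1)c1cc(OCc9ccccc9)c(OCc9ccccc9)c(OCc9ccccc9)c1 | intermediate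
26 | octadeca-O-benzyl trimer bis-gallate, top unit all-cis (2R,3R,4S), top 3-OH free | O=C(O[C@@H]1[C@@H](c2c(OCc9ccccc9)cc(OCc9ccccc9)c3c2O[C@H](c2ccc(OCc9ccccc9)c(OCc9ccccc9)c2)[C@H](OC(=O)c2cc(OCc9ccccc9)c(OCc9ccccc9)c(OCc9ccccc9)c2)C3)c2c(OCc9ccccc9)cc(OCc9ccccc9)c([C@@H]3c4c(OCc9ccccc9)cc(OCc9ccccc9)cc4O[C@H](c4ccc(OCc9ccccc9)c(OCc9ccccc9)c4)[C@@H]3O)c2O[C@@H]1c1ccc(OCc9ccccc9)c(OCc9ccccc9)c1)c1cc(OCc9ccccc9)c(OCc9ccccc9)c(OCc9ccccc9)c1 | intermediate
27 | target | O=C(O[C@@H]1[C@@H](c2c(O)cc(O)c3c2O[C@H](c2ccc(O)c(O)c2)[C@H](OC(=O)c2cc(O)c(O)c(O)c2)C3)c2c(O)cc(O)c([C@@H]3c4c(O)cc(O)cc4O[C@H](c4ccc(O)c(O)c4)[C@@H]3O)c2O[C@@H]1c1ccc(O)c(O)c1)c1cc(O)c(O)c(O)c1 | target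

Total step count: 18. Longest linear sequence: 13 steps (1 to 27 through steps 1–5 and 11–18; the branch from 7 through steps 6–10 and 11–18 is equally long).

Steps most likely to fail

Step 16 (unmasking of the enol ether).
- What may go wrong: the acetal exchange may stall at the crowded enol oxygen. The methoxymethyl fragment may be transferred to carbon. The silyl Lewis acid may ionise the allylic O1–C2 bond, with loss of configuration at C2. The ketonisation may lose its kinetic facial bias at C4.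
- Fallback: it sets out from 23 and returns at 25, and uses only known, acid-free reactions. Dimethyldioxirane (acetone, −40 °C) oxidises the electron-rich enol double bond from the face opposite ring B in a Rubottom-type oxidation. The adduct collapses on neutral aqueous work-up, with loss of the methoxymethyl group, to the 4-hydroxyflavan-3-one bis-gallate F1. SmI2 (THF/MeOH, −78 °C), the known reductant for alpha-oxygenated ketones, then removes the tertiary, doubly benzylic hydroxyl group. Methanol protonates the samarium enolate from the open face to give 25.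

Step 13 (key step).
- What may go wrong: facial selectivity may be poor because the catalyst is mismatched with the dimer, or because the neutral ortho-quinone methide closes without the catalyst. The selectivity may erode through re-ionisation of the product. Hydride may be transferred from C2–H of the product to the cation. Ring B may close slowly and irreversibly onto C4.
- Fallback: it sets out from 18 and returns at 20, and replaces catalyst control by separation and recycling. An achiral acid, diphenyl phosphate (5 mol %, toluene, −20 °C), effects the ordinary cyclodehydration of the ortho-hydroxyaryl allylic alcohol. This gives 20 together with the (2S)-flav-3-ene epimer F2. Because the dimer is enantiopure the two are diastereomers, and they are separated on amine-deactivated silica or by preparative HPLC. F2 is returned to the same acid, which re-opens its allylic aryl ether to 19 and re-establishes the mixture, so the material is funnelled into 20 over a few cycles.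

Step 11 (fragment union).
- What may go wrong: the crowded ketone may resist 1,2-addition, so that conjugate addition or simple protonation of the aryllithium takes over.
- Fallback: it gives up the ring construction in favour of the known aryllithium/flavan-4-one entry to 4α-linked units. It sets out from 2 and 6 and returns at 27.
 - Benzylation of 2 (NaH, BnBr, DMF) gives penta-O-benzylepicatechin F3.
 - DDQ in wet CH2Cl2 gives the 4β-alcohol F4.
 - Dess–Martin periodinane gives the flavan-4-one F5.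
 - Aryllithium 16, made from 6 as in step 11, adds to this cyclic, less crowded ketone to give the tertiary benzylic alcohol F6.
 - Bu3SnH/CF3CO2H (CH2Cl2, 0 °C) ionises it and delivers hydride to the face opposite the 2-aryl and 3-benzyloxy groups, giving the all-cis protected trimer F7.
 - Desilylation as in step 14 gives the diol F8, and esterification with 22 as in step 15 gives the bis-gallate F9.
 - Hydrogenolysis as in step 18, which also removes the top 3-O-benzyl group, gives 27.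

Further compounds
F1 | step 16 | (2R)-4-hydroxy-4-(dimer-8-yl)flavan-3-one bis-gallate, 4-OH trans to ring B | O=C(O[C@@H]1[C@@H](c2c(OCc9ccccc9)cc(OCc9ccccc9)c3c2O[C@H](c2ccc(OCc9ccccc9)c(OCc9ccccc9)c2)[C@H](OC(=O)c2cc(OCc9ccccc9)c(OCc9ccccc9)c(OCc9ccccc9)c2)C3)c2c(OCc9ccccc9)cc(OCc9ccccc9)c([C@]3(O)c4c(OCc9ccccc9)cc(OCc9ccccc9)cc4O[C@H](c4ccc(OCc9ccccc9)c(OCc9ccccc9)c4)C3=O)c2O[C@@H]1c1ccc(OCc9ccccc9)c(OCc9ccccc9)c1)c1cc(OCc9ccccc9)c(OCc9ccccc9)c(OCc9ccccc9)c1
F2 | step 13 | (2S)-epimer of 20 | CC(C)(C)[Si](C)(C)O[C@@H]1[C@@H](c2c(OCc9ccccc9)cc(OCc9ccccc9)c3c2O[C@H](c2ccc(OCc9ccccc9)c(OCc9ccccc9)c2)[C@H](O[Si](C)(C)C(C)(C)C)C3)c2c(OCc9ccccc9)cc(OCc9ccccc9)c(C3=C(OCOC)[C@H](c4ccc(OCc9ccccc9)c(OCc9ccccc9)c4)Oc4cc(OCc9ccccc9)cc(OCc9ccccc9)c34)c2O[C@@H]1c1ccc(OCc9ccccc9)c(OCc9ccccc9)c1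
F3 | step 11 | 3,5,7,3',4'-penta-O-benzyl-(−)-epicatechin | c1c(OCc9ccccc9)cc(OCc9ccccc9)c2c1O[C@H](c1ccc(OCc9ccccc9)c(OCc9ccccc9)c1)[C@H](OCc9ccccc9)C2
F4 | step 11 | 4β-hydroxy-penta-O-benzylepicatechin | C(c9ccccc9)O[C@@H]1[C@@H](O)c2c(OCc9ccccc9)cc(OCc9ccccc9)cc2O[C@@H]1c1ccc(OCc9ccccc9)c(OCc9ccccc9)c1
F5 | step 11 | penta-O-benzyl flavan-4-one (2,3-cis) | C(c9ccccc9)O[C@@H]1C(=O)c2c(OCc9ccccc9)cc(OCc9ccccc9)cc2O[C@@H]1c1ccc(OCc9ccccc9)c(OCc9ccccc9)c1
F6 | step 11 | tertiary benzylic alcohol, top C4 configuration not defined | CC(C)(C)[Si](C)(C)O[C@@H]1[C@@H](c2c(OCc9ccccc9)cc(OCc9ccccc9)c3c2O[C@H](c2ccc(OCc9ccccc9)c(OCc9ccccc9)c2)[C@H](O[Si](C)(C)C(C)(C)C)C3)c2c(OCc9ccccc9)cc(OCc9ccccc9)c(C3(O)c4c(OCc9ccccc9)cc(OCc9ccccc9)cc4O[C@H](c4ccc(OCc9ccccc9)c(OCc9ccccc9)c4)[C@@H]3OCc9ccccc9)c2O[C@@H]1c1ccc(OCc9ccccc9)c(OCc9ccccc9)c1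
F7 | step 11 | all-cis top-3-O-benzyl trimer, bis-TBS | CC(C)(C)[Si](C)(C)O[C@@H]1[C@@H](c2c(OCc9ccccc9)cc(OCc9ccccc9)c3c2O[C@H](c2ccc(OCc9ccccc9)c(OCc9ccccc9)c2)[C@H](O[Si](C)(C)C(C)(C)C)C3)c2c(OCc9ccccc9)cc(OCc9ccccc9)c([C@@H]3c4c(OCc9ccccc9)cc(OCc9ccccc9)cc4O[C@H](c4ccc(OCc9ccccc9)c(OCc9ccccc9)c4)[C@@H]3OCc9ccccc9)c2O[C@@H]1c1ccc(OCc9ccccc9)c(OCc9ccccc9)c1
F8 | step 11 | all-cis top-3-O-benzyl trimer diol | O[C@@H]1[C@@H](c2c(OCc9ccccc9)cc(OCc9ccccc9)c3c2O[C@H](c2ccc(OCc9ccccc9)c(OCc9ccccc9)c2)[C@H](O)C3)c2c(OCc9ccccc9)cc(OCc9ccccc9)c([C@@H]3c4c(OCc9ccccc9)cc(OCc9ccccc9)cc4O[C@H](c4ccc(OCc9ccccc9)c(OCc9ccccc9)c4)[C@@H]3OCc9ccccc9)c2O[C@@H]1c1ccc(OCc9ccccc9)c(OCc9ccccc9)c1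
F9 | step 11 | all-cis top-3-O-benzyl trimer bis(tri-O-benzylgallate) | O=C(O[C@@H]1[C@@H](c2c(OCc9ccccc9)cc(OCc9ccccc9)c3c2O[C@H](c2ccc(OCc9ccccc9)c(OCc9ccccc9)c2)[C@H](OC(=O)c2cc(OCc9ccccc9)c(OCc9ccccc9)c(OCc9ccccc9)c2)C3)c2c(OCc9ccccc9)cc(OCc9ccccc9)c([C@@H]3c4c(OCc9ccccc9)cc(OCc9ccccc9)cc4O[C@H](c4ccc(OCc9ccccc9)c(OCc9ccccc9)c4)[C@@H]3OCc9ccccc9)c2O[C@@H]1c1ccc(OCc9ccccc9)c(OCc9ccccc9)c1)c1cc(OCc9ccccc9)c(OCc9ccccc9)c(OCc9ccccc9)c1
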